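**Retrosynthetic overview**
1. Target 15 ⇐ salicylic acid 13 by one-pot tetrabromination; the CO2H group is the placeholder for the ring-A ortho-Br (ipso-bromodecarboxylation), and the ring-B Br next to the ether oxygen is carried in from the start.
2. 13 ⇐ methyl salicylate 11 by O-demethylation and saponification.
3. Ring A of 11 ⇐ formal [3+3] benzannulation: intermolecular Mukaiyama aldol addition of bis(silyloxy)diene 8 to 1,1,3,3-tetramethoxypropane 9, then aldol-type closure and aromatisation.
4. 8 ⇐ β-keto ester 6 ⇐ intermolecular crossed Claisen condensation of aryloxyacetate 3 with the enolate of methyl acetate; 3 ⇐ phenol 1 + methyl bromoacetate 2.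
5. Ring order: ring B is bought intact (in 1); ring A is the only ring formed (step 5).

Assumption: the target is achiral (no stereocentre or stereogenic double bond), so no stereocontrol is needed; LDA is used as the commercial solution.

**Step 1**
Reactants: 1 2-bromo-6-methoxyphenol; 2 methyl bromoacetate
Product: 3 methyl 2-(2-bromo-6-methoxyphenoxy)acetate
Conditions: K2CO3 (1.5 eq), acetone, reflux
Reagents that add atoms: none
Why: Williamson ether synthesis; the phenoxide displaces the activated primary α-bromo ester by SN2, and no stereocentre is involved.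

**Step 2**
Reactants: 3 methyl 2-(2-bromo-6-methoxyphenoxy)acetate; 4 methyl acetate
Product: 6 methyl 4-(2-bromo-6-methoxyphenoxy)-3-oxobutanoate, via lithium enolate of methyl acetate 5 (not isolated)
Conditions: LDA (2.2 eq), MeOAc (2.2 eq), THF, −78 °C; then 3, −78 → −20 °C; cold 1 M HCl
Reagents that add atoms: none
Why: Crossed Claisen condensation; the preformed ester enolate attacks the more electrophilic α-aryloxy ester, and deprotonation of the β-keto ester product makes it irreversible.

**Step 3**
Reactants: 6 methyl 4-(2-bromo-6-methoxyphenoxy)-3-oxobutanoate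
Product: 7 methyl 4-(2-bromo-6-methoxyphenoxy)-3-(trimethylsilyloxy)but-2-enoate (E/Z mixture)
Conditions: Me3SiCl (1.5 eq), Et3N (1.5 eq), toluene, 20 °C, 48 h; filter, concentrate
Reagents that add atoms: chlorotrimethylsilane, C[Si](C)(C)Cl
Why: Soft enolisation and O-silylation of the β-keto ester give the silyl enol ether; both geometries converge later.

**Step 4**
Reactants: 7 methyl 4-(2-bromo-6-methoxyphenoxy)-3-(trimethylsilyloxy)but-2-enoate
Product: 8 4-(2-bromo-6-methoxyphenoxy)-1-methoxy-1,3-bis(trimethylsilyloxy)buta-1,3-diene (used crude)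
Conditions: LDA (1.3 eq), THF, −78 °C; Me3SiCl (1.5 eq), −78 → 20 °C; hexane, filter under Ar
Reagents that add atoms: chlorotrimethylsilane, C[Si](C)(C)Cl
Why: Vinylogous (γ) deprotonation and O-silylation of the dienolate give the 1,3-bis(silyl enol ether), a masked β-keto ester dianion; the aryl bromide is inert to LDA at −78 °C.

**Step 5**
Reactants: 8 4-(2-bromo-6-methoxyphenoxy)-1-methoxy-1,3-bis(trimethylsilyloxy)buta-1,3-diene; 9 1,1,3,3-tetramethoxypropane
Product: 11 methyl 3-(2-bromo-6-methoxyphenoxy)-2-hydroxybenzoate, via open-chain Mukaiyama aldol adduct 10 (not isolated)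
Conditions: Me3SiOTf (0.1–0.3 eq), CH2Cl2, −78 → 20 °C, 16 h; 10 % aq. HCl
Reagents that add atoms: none
Why: Formal [3+3] benzannulation; the diene terminus adds to the acetal-derived oxocarbenium ion (intermolecular Mukaiyama aldol), the central carbon closes onto the second acetal, and loss of methanol aromatises, erasing the two transient stereocentres of 10.

**Step 6**
Reactants: 11 methyl 3-(2-bromo-6-methoxyphenoxy)-2-hydroxybenzoate
Product: 12 methyl 3-(2-bromo-6-hydroxyphenoxy)-2-hydroxybenzoate
Conditions: BBr3 (3 eq), CH2Cl2, −78 → 0 °C; ice-water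
Reagents that add atoms: none
Why: Lewis-acid O-demethylation of the aryl methyl ether (bromide attacks the O–CH3 carbon); the diaryl ether and aryl bromide are untouched, and any ester cleavage is harmless because step 7 hydrolyses it anyway.

**Step 7**
Reactants: 12 methyl 3-(2-bromo-6-hydroxyphenoxy)-2-hydroxybenzoate
Product: 13 3-(2-bromo-6-hydroxyphenoxy)-2-hydroxybenzoic acid
Conditions: LiOH·H2O (5 eq), THF/H2O 3:1, 50 °C; then 1 M HCl to pH 1–2
Reagents that add atoms: lithium hydroxide, [Li+].[OH-]
Why: Ester saponification (BAc2); the electron-rich phenoxide rings cannot undergo Smiles rearrangement, so the ether connectivity is kept.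

**Step 8**
Reactants: 13 3-(2-bromo-6-hydroxyphenoxy)-2-hydroxybenzoic acid
Product: 15 3,4,6-tribromo-2-(3,5-dibromo-2-hydroxyphenoxy)phenol, via tribromo salicylic acid 14 (not isolated)
Conditions: Br2 (4.2 eq), NaOAc (5 eq), AcOH/H2O 3:1, 0 → 25 °C; aq. NaHSO3
Reagents that add atoms: bromine, BrBr
Why: Electrophilic aromatic bromination ortho and para to each free OH; on ring A the only free ortho site carries CO2H, so the fourth bromine enters by ipso-bromodecarboxylation, and the bisulfite work-up reduces any over-brominated dienone back to the phenol.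

**Compound list**
1 | 2-bromo-6-methoxyphenol | COc1cccc(Br)c1O | starting material
2 | methyl bromoacetate | COC(=O)CBr | starting material
3 | methyl 2-(2-bromo-6-methoxyphenoxy)acetate | COC(=O)COc1c(Br)cccc1OC | intermediate
4 | methyl acetate | COC(C)=O | starting material
5 | lithium enolate of methyl acetate (lithium 1-methoxyethenolate) | [Li+].[O-]C(=C)OC | intermediate
6 | methyl 4-(2-bromo-6-methoxyphenoxy)-3-oxobutanoate | COC(=O)CC(=O)COc1c(Br)cccc1OC | intermediate
7 | methyl 4-(2-bromo-6-methoxyphenoxy)-3-(trimethylsilyloxy)but-2-enoate (E/Z mixture, geometry not defined) | COC(=O)C=C(O[Si](C)(C)C)COc1c(Br)cccc1OC | intermediate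
8 | 4-(2-bromo-6-methoxyphenoxy)-1-methoxy-1,3-bis(trimethylsilyloxy)buta-1,3-diene (isomer mixture, geometry not defined) | COC(O[Si](C)(C)C)=CC(O[Si](C)(C)C)=COc1c(Br)cccc1OC | intermediate
9 | 1,1,3,3-tetramethoxypropane | COC(OC)CC(OC)OC | starting material
10 | methyl 4-(2-bromo-6-methoxyphenoxy)-5,7,7-trimethoxy-3-(trimethylsilyloxy)hept-2-enoate (diastereomer mixture, centres erased in the same step) | COC(=O)C=C(O[Si](C)(C)C)C(Oc1c(Br)cccc1OC)C(OC)CC(OC)OC | intermediate
11 | methyl 3-(2-bromo-6-methoxyphenoxy)-2-hydroxybenzoate | COC(=O)c1cccc(Oc2c(Br)cccc2OC)c1O | intermediate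
12 | methyl 3-(2-bromo-6-hydroxyphenoxy)-2-hydroxybenzoate | COC(=O)c1cccc(Oc2c(Br)cccc2O)c1O | intermediate
13 | 3-(2-bromo-6-hydroxyphenoxy)-2-hydroxybenzoic acid | OC(=O)c1cccc(Oc2c(Br)cccc2O)c1O | intermediate
14 | 5-bromo-2-hydroxy-3-(2,3,5-tribromo-6-hydroxyphenoxy)benzoic acid | OC(=O)c1cc(Br)cc(Oc2c(Br)c(Br)cc(Br)c2O)c1O | intermediate
15 | 3,4,6-tribromo-2-(3,5-dibromo-2-hydroxyphenoxy)phenol (achiral) | Oc1c(Br)cc(Br)cc1Oc1c(O)c(Br)cc(Br)c1Br | target

**Totals**
Total steps: 8. Longest linear sequence: 8 (1 → 15).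

**Three steps most likely to fail, with fallbacks**

Step 5 ([3+3] benzannulation; moisture-sensitive diene, moderate yield). The fallback sets out from 6 and comes back at 11 by a Michael/aldol/dehydrogenation sequence. Conjugate addition of 6 to acrolein (cat. Et3N, MeCN, 0 °C) gives methyl 2-[2-(2-bromo-6-methoxyphenoxy)acetyl]-5-oxopentanoate F1. Acid-mediated intramolecular aldol condensation of the ArO-CH2 carbon onto the aldehyde (p-TsOH, toluene, 80 °C, water removal) gives methyl 3-(2-bromo-6-methoxyphenoxy)-2-oxocyclohex-3-ene-1-carboxylate F2. Dehydrogenation with DDQ (dioxane, 90 °C) then gives 11.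

Step 8 (tetrabromination with ipso-bromodecarboxylation; may stall at acid 14 or over-brominate). The fallback sets out from 13 and comes back at 15 by separating the two events. Protodecarboxylation of 13 (Ag2CO3 10 mol %, AcOH cat., DMSO, 120 °C) gives 3-bromo-2-(2-hydroxyphenoxy)phenol F3. Plain OH-directed tetrabromination of F3 (Br2 4.1 eq, NaOAc, AcOH, 0 → 20 °C) then gives 15.

Step 2 (crossed Claisen; competing enolisation or self-condensation of 3). The fallback sets out from 3 and comes back at 6 by the acyl-Meldrum's acid route. Saponification of 3 (LiOH, THF/H2O; HCl) gives 2-(2-bromo-6-methoxyphenoxy)acetic acid F4. C-acylation of Meldrum's acid with F4 (DCC, DMAP, CH2Cl2, 0 → 20 °C) gives 5-[2-(2-bromo-6-methoxyphenoxy)-1-hydroxyethylidene]-2,2-dimethyl-1,3-dioxane-4,6-dione F5. Refluxing F5 in methanol (ring opening and decarboxylation) gives 6.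

**Further compounds**
F1 | step 5 | methyl 2-[2-(2-bromo-6-methoxyphenoxy)acetyl]-5-oxopentanoate (racemic, centre erased later) | COC(=O)C(CCC=O)C(=O)COc1c(Br)cccc1OC
F2 | step 5 | methyl 3-(2-bromo-6-methoxyphenoxy)-2-oxocyclohex-3-ene-1-carboxylate (racemic, centre erased on aromatisation) | COC(=O)C1CCC=C(Oc2c(Br)cccc2OC)C1=O
F3 | step 8 | 3-bromo-2-(2-hydroxyphenoxy)phenol | Oc1ccccc1Oc1c(O)cccc1Br
F4 | step 2 | 2-(2-bromo-6-methoxyphenoxy)acetic acid | OC(=O)COc1c(Br)cccc1OC
F5 | step 2 | 5-[2-(2-bromo-6-methoxyphenoxy)-1-hydroxyethylidene]-2,2-dimethyl-1,3-dioxane-4,6-dione | CC1(C)OC(=O)C(=C(O)COc2c(Br)cccc2OC)C(=O)O1
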